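The leftover comes first: the coupling partner charged above the substrate is 10.0 mM in Monday's and in Tuesday's. Call it the charged excess.

- Monday's: substrate 20 mM; coupling partner 30.0 mM; time 5.0 d
- Tuesday's: substrate 20 mM; coupling partner 30.0 mM; time 3.0 d

    substrate + coupling partner ⇌ isomer of the product (K1 = 7310 L mol⁻¹, k1 = 3.51 × 10⁻⁴ L mol⁻¹ s⁻¹)
    substrate + coupling partner ⇌ target (K2 = 425 L mol⁻¹, k2 = 0.00100 L mol⁻¹ s⁻¹)
    coupling partner + target → over-reaction product (k3 = 4.11 × 10⁻⁴ L mol⁻¹ s⁻¹)

- which of these there is most of at the end, counted by the substrate in it, Monday's (target / substrate / over-reaction product / isomer of the product)
- which of these there is most of at the end, counted by the substrate in it, Tuesday's (target / substrate / over-reaction product / isomer of the product)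
- final amount of the leader among these, as a percentage of the substrate charged, in Monday's
- final amount of the leader among these, as a percentage of the substrate charged, in Tuesday's

Which reagent is charged in the smaller amount? The substrate, 20 mM against 30.0 mM.

Write its balance. [substrate] + [target] + [isomer of the product] + [over-reaction product] = 20 mM.

And the coupling partner's? The over-reaction product carries two coupling partners, so [coupling partner] + [target] + [isomer of the product] + [over-reaction product] + [over-reaction product] = 30.0 mM.

Subtract them. [over-reaction product] = charged excess + [substrate] − [coupling partner].

Is the excess a ceiling? Not strictly. As a share of the substrate charged it is 50.0%, and at this charge the over-reaction product passes that line whenever [substrate] stands above [coupling partner].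

Now commit to numbers. On Tuesday's charge, substrate has a forward half-life of 0.27 d on the path to target, far shorter than the 3.0 d run. So I let substrate go first and split it by forward rates. The ratio of the forward constants, the selectivity factor, is 2.85 for target, which in this reckoning sends 74.0% to target, or 14.8 mM.

The coupling partner left is then the excess. Step 3 removes one target per coupling partner, so [target] − [coupling partner] stays at 4.80 mM. Integrating gives over-reaction product at 40.3% on Monday's, ahead of target at 33.7%. On Tuesday's it gives 33.7%, behind target at 40.4%.

Where is that weak? In the way back. At [coupling partner] equal to the excess, step 2 favours target over substrate by 4.25, and step 1 favours the isomer of the product by 73.1. Target may leak towards the isomer, so my Tuesday's call is shaky.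

The forecast, where my reckoning puts target first on Tuesday's, names over-reaction product at 41% (36% to 45%) on Monday's and over-reaction product at 35% (30% to 39%) on Tuesday's, since its quick estimate “puts the over-reaction product narrowly ahead of the target and isomer by day 3”.

Both flasks end led by over-reaction product, 41.6% on Monday's and 34.9% on Tuesday's. My Tuesday's call failed: target stands at 26.2% and the isomer of the product at 28.3%. Target's half-life by step 3 is 0.65 d on Tuesday's charge. On Monday's at 5.00 d the same half-life reads 5.4 d, with coupling partner down to 12% of its charge. Monday's balance, with the substrate and coupling partner left in that flask, gives over-reaction product at 41.6%. Monday's neighbour, charged with 50 mM of substrate, has a deficit of 20.0 mM, and with 50.0% of its substrate and 2.32% of its coupling partner left, the balance gives over-reaction product at 8.61% of its substrate.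

(The constants used here are those of an exercise; what happens was integrated by code.)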